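**Retrosynthetic overview**

1. The target, guibourtinidol-(4α→8)-fisetinidol, comes from a penta-O-benzyl tribromide by one hydrogenolysis; the bromines at C6 of each benzo ring and at C6' of the lower catechol ring are temporary blocking groups.
2. The C4–C8 interflavan bond is cut to a flavan-4-yl cation (from the upper 2,3-trans-flavan-3,4-diol) and C8 of a fisetinidol benzyl ether; attack anti to the 3-OH sets C4.
3. Both partners come from 2,3-trans-dihydroflavonols: a reductase-like transfer hydrogenation resolves each racemate, and the lower unit is then deoxygenated at C4.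
4. Each dihydroflavonol is made in one flask from a shared 5-bromo-2-hydroxyacetophenone and a benzaldehyde: aldol to the 2'-hydroxychalcone, then oxidative oxa-Michael ring closure (chalcone synthase, chalcone isomerase and flavanone 3-hydroxylase logic).
5. Ring order: pyran ring C (upper unit) and pyran ring F (lower unit) are each closed from an open-chain chalcone before the interflavan bond is made; no ring is formed after the coupling.

Assumption: the three O-benzylated building blocks (4'-benzyloxy-2'-hydroxyacetophenone, 4-benzyloxybenzaldehyde, 3,4-dibenzyloxybenzaldehyde) are bought as catalogue items. TsDPEN = N-tosyl-1,2-diphenylethane-1,2-diamine, bound as its monoanion.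

**Route**

Step 1
Reactants: 1 1-[4-(benzyloxy)-2-hydroxyphenyl]ethanone
Product: 2 1-[4-(benzyloxy)-5-bromo-2-hydroxyphenyl]ethanone
Conditions: NBS (1.0 equiv), MeCN, 0 °C to rt
Reagents that add atoms: N-bromosuccinimide, O=C1CCC(=O)N1Br
Why: Electrophilic aromatic bromination goes to C5, which is para to the free OH, ortho to the benzyloxy group and less hindered than C3 between the two oxygens, and this bromine later blocks C6 of the benzo ring in both flavan units.

Step 2
Reactants: 2 1-[4-(benzyloxy)-5-bromo-2-hydroxyphenyl]ethanone; 3 4-(benzyloxy)benzaldehyde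
Product: 5 rac-(2R,3R)-7-(benzyloxy)-2-[4-(benzyloxy)phenyl]-6-bromo-3-hydroxy-2,3-dihydro-4H-chromen-4-one, via chalcone 4 (not isolated)
Conditions: KOH (aq), EtOH/THF, rt; then 30% H2O2, 0 °C, 3 h; AcOH quench
Reagents that add atoms: hydrogen peroxide, OO
Why: Claisen–Schmidt condensation gives the (E)-2'-hydroxychalcone, whose phenoxide then undergoes Algar–Flynn–Oyamada oxidative cyclisation (6-endo oxa-Michael closure with hydroxylation at the enolate carbon), which for a chalcone without a 6'-substituent held at 0 °C stops at the dihydroflavonol, the base-equilibrated diequatorial 2,3-trans isomer, formed as a racemate.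

Step 3
Reactants: 5 rac-(2R,3R)-7-(benzyloxy)-2-[4-(benzyloxy)phenyl]-6-bromo-3-hydroxy-2,3-dihydro-4H-chromen-4-one
Product: 6 (2R,3S,4R)-7-(benzyloxy)-2-[4-(benzyloxy)phenyl]-6-bromo-3,4-dihydro-2H-chromene-3,4-diol
Conditions: RuCl(p-cymene)[(S,S)-TsDPEN] (1 mol %), HCO2H/Et3N (5:2), CH2Cl2, 25 °C, stopped at about 45% conversion; the unreacted (2S,3S)-ketone is removed on silica
Reagents that add atoms: none
Why: Proposed new method: Noyori–Ikariya asymmetric transfer hydrogenation run as a kinetic resolution, in which the (S,S)-catalyst's preferred carbonyl face coincides with axial hydride delivery only for the (2R,3R)-ketone (2-aryl and 3-OH equatorial), so that enantiomer alone is reduced and gives the 3,4-trans (4R) alcohol while C2 and C3 are selected in absolute terms; the closest known reaction is the Ru/TsDPEN transfer-hydrogenative kinetic resolution of racemic flavanones to cis-flavan-4-ols.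

Step 4
Reactants: 7 3,4-bis(benzyloxy)benzaldehyde
Product: 8 4,5-bis(benzyloxy)-2-bromobenzaldehyde
Conditions: Br2 (1.05 equiv), NaOAc, AcOH, rt
Reagents that add atoms: bromine, BrBr
Why: Electrophilic aromatic bromination para to the 3-benzyloxy group (as in the 6-bromination of veratraldehyde) masks the one catechol-ring carbon of the future nucleophile that could compete with C8 in the Friedel–Crafts coupling.

Step 5
Reactants: 2 1-[4-(benzyloxy)-5-bromo-2-hydroxyphenyl]ethanone; 8 4,5-bis(benzyloxy)-2-bromobenzaldehyde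
Product: 10 rac-(2R,3R)-7-(benzyloxy)-2-[4,5-bis(benzyloxy)-2-bromophenyl]-6-bromo-3-hydroxy-2,3-dihydro-4H-chromen-4-one, via chalcone 9 (not isolated)
Conditions: KOH (aq), EtOH/THF, rt; then 30% H2O2, 0 °C, 3 h; AcOH quench
Reagents that add atoms: hydrogen peroxide, OO
Why: The same Claisen–Schmidt condensation and Algar–Flynn–Oyamada oxidative cyclisation as in step 2 close pyran ring F and give the racemic 2,3-trans-dihydroflavonol, the electron-rich aryl group at the β-carbon favouring six-membered over aurone ring closure.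

Step 6
Reactants: 10 rac-(2R,3R)-7-(benzyloxy)-2-[4,5-bis(benzyloxy)-2-bromophenyl]-6-bromo-3-hydroxy-2,3-dihydro-4H-chromen-4-one
Product: 12 (2R,3S)-7-(benzyloxy)-2-[4,5-bis(benzyloxy)-2-bromophenyl]-6-bromo-3,4-dihydro-2H-chromen-3-ol, via flavan-3,4-diol 11 (not isolated)
Conditions: RuCl(p-cymene)[(S,S)-TsDPEN] (1 mol %), HCO2H/Et3N (5:2), CH2Cl2, 25 °C, to about 45% conversion; then Et3SiH (5 equiv), TFA, −20 to 0 °C; the unreacted (2S,3S)-ketone is removed on silica
Reagents that add atoms: none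
Why: Proposed new method: the kinetic resolution of step 3 fixes C2 and C3 by reducing only the (2R,3R)-ketone, and cold TFA then ionises the doubly oxygen-stabilised benzylic alcohol so that Et3SiH quenches the C4 cation (Kursanov–Parnes ionic hydrogenation, the leucoanthocyanidin reductase counterpart) while the unreduced α-hydroxy ketone is not activated; the closest known reactions are the flavanone kinetic resolution by transfer hydrogenation and the hydride reduction of flavan-3,4-diols to flavan-3-ols in TFA.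

Step 7
Reactants: 6 (2R,3S,4R)-7-(benzyloxy)-2-[4-(benzyloxy)phenyl]-6-bromo-3,4-dihydro-2H-chromene-3,4-diol; 12 (2R,3S)-7-(benzyloxy)-2-[4,5-bis(benzyloxy)-2-bromophenyl]-6-bromo-3,4-dihydro-2H-chromen-3-ol
Product: 14 (2R,3S,4S)-7-(benzyloxy)-4-[(2R,3S)-7-(benzyloxy)-2-[4,5-bis(benzyloxy)-2-bromophenyl]-6-bromo-3-hydroxy-3,4-dihydro-2H-chromen-8-yl]-2-[4-(benzyloxy)phenyl]-6-bromo-3,4-dihydro-2H-chromen-3-ol, via flavan-4-yl cation 13 (not isolated)
Conditions: 12 (3 equiv), BF3·OEt2 (0.2 equiv), CH2Cl2, −30 to 0 °C, slow addition of 6; excess 12 recovered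
Reagents that add atoms: none
Why: Lewis-acid ionisation of the benzylic C4–OH gives the flavan-4-yl cation (the extender unit of proanthocyanidin biosynthesis), which alkylates 12 in a Friedel–Crafts reaction at C8, the only position still activated by two oxygens once C6 and C6' carry bromine, and the nucleophile adds anti to the 3-OH of the 2,3-trans cation to set the 3,4-trans (4S, 4α) centre, with dimers from residual wrong enantiomers or from 4β attack removed as diastereomers by chromatography.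

Step 8
Reactants: 14 (2R,3S,4S)-7-(benzyloxy)-4-[(2R,3S)-7-(benzyloxy)-2-[4,5-bis(benzyloxy)-2-bromophenyl]-6-bromo-3-hydroxy-3,4-dihydro-2H-chromen-8-yl]-2-[4-(benzyloxy)phenyl]-6-bromo-3,4-dihydro-2H-chromen-3-ol
Product: 15 (2R,3S,4S)-4-[(2R,3S)-2-(3,4-dihydroxyphenyl)-3,7-dihydroxy-3,4-dihydro-2H-chromen-8-yl]-2-(4-hydroxyphenyl)-3,4-dihydro-2H-chromene-3,7-diol
Conditions: H2 (1 atm), Pd(OH)2/C, Et3N (4 equiv), THF/MeOH/H2O, rt; Sephadex LH-20
Reagents that add atoms: none
Why: Catalytic hydrogenolysis cleaves the five benzyl ethers and, with Et3N taking up HBr, hydrodehalogenates the three aryl bromides without touching the interflavan bond or any stereocentre.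

**Compound list**

1 | 1-[4-(benzyloxy)-2-hydroxyphenyl]ethanone | CC(=O)c1ccc(OCc2ccccc2)cc1O | starting material
2 | 1-[4-(benzyloxy)-5-bromo-2-hydroxyphenyl]ethanone | CC(=O)c1cc(Br)c(OCc2ccccc2)cc1O | intermediate
3 | 4-(benzyloxy)benzaldehyde | O=Cc1ccc(OCc2ccccc2)cc1 | starting material
4 | (E)-1-[4-(benzyloxy)-5-bromo-2-hydroxyphenyl]-3-[4-(benzyloxy)phenyl]prop-2-en-1-one | O=C(/C=C/c1ccc(OCc2ccccc2)cc1)c1cc(Br)c(OCc2ccccc2)cc1O | intermediate
5 | rac-(2R,3R)-7-(benzyloxy)-2-[4-(benzyloxy)phenyl]-6-bromo-3-hydroxy-2,3-dihydro-4H-chromen-4-one (2,3-trans racemate; the 2R,3R enantiomer is drawn) | O=C1[C@H](O)[C@@H](c2ccc(OCc3ccccc3)cc2)Oc2cc(OCc3ccccc3)c(Br)cc21 | intermediate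
6 | (2R,3S,4R)-7-(benzyloxy)-2-[4-(benzyloxy)phenyl]-6-bromo-3,4-dihydro-2H-chromene-3,4-diol (2,3-trans-3,4-trans) | O[C@H]1[C@H](O)[C@@H](c2ccc(OCc3ccccc3)cc2)Oc2cc(OCc3ccccc3)c(Br)cc21 | intermediate
7 | 3,4-bis(benzyloxy)benzaldehyde | O=Cc1ccc(OCc2ccccc2)c(OCc2ccccc2)c1 | starting material
8 | 4,5-bis(benzyloxy)-2-bromobenzaldehyde | O=Cc1cc(OCc2ccccc2)c(OCc2ccccc2)cc1Br | intermediate
9 | (E)-1-[4-(benzyloxy)-5-bromo-2-hydroxyphenyl]-3-[4,5-bis(benzyloxy)-2-bromophenyl]prop-2-en-1-one | O=C(/C=C/c1cc(OCc2ccccc2)c(OCc2ccccc2)cc1Br)c1cc(Br)c(OCc2ccccc2)cc1O | intermediate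
10 | rac-(2R,3R)-7-(benzyloxy)-2-[4,5-bis(benzyloxy)-2-bromophenyl]-6-bromo-3-hydroxy-2,3-dihydro-4H-chromen-4-one (2,3-trans racemate; the 2R,3R enantiomer is drawn) | O=C1[C@H](O)[C@@H](c2cc(OCc3ccccc3)c(OCc3ccccc3)cc2Br)Oc2cc(OCc3ccccc3)c(Br)cc21 | intermediate
11 | (2R,3S,4R)-7-(benzyloxy)-2-[4,5-bis(benzyloxy)-2-bromophenyl]-6-bromo-3,4-dihydro-2H-chromene-3,4-diol | O[C@H]1[C@H](O)[C@@H](c2cc(OCc3ccccc3)c(OCc3ccccc3)cc2Br)Oc2cc(OCc3ccccc3)c(Br)cc21 | intermediate
12 | (2R,3S)-7-(benzyloxy)-2-[4,5-bis(benzyloxy)-2-bromophenyl]-6-bromo-3,4-dihydro-2H-chromen-3-ol | O[C@H]1Cc2cc(Br)c(OCc3ccccc3)cc2O[C@@H]1c1cc(OCc2ccccc2)c(OCc2ccccc2)cc1Br | intermediate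
13 | (2R,3S)-7-(benzyloxy)-2-[4-(benzyloxy)phenyl]-6-bromo-3-hydroxy-3,4-dihydro-2H-chromen-4-ylium (C4 cation) | O[C@H]1[CH+]c2cc(Br)c(OCc3ccccc3)cc2O[C@@H]1c1ccc(OCc2ccccc2)cc1 | intermediate
14 | (2R,3S,4S)-7-(benzyloxy)-4-[(2R,3S)-7-(benzyloxy)-2-[4,5-bis(benzyloxy)-2-bromophenyl]-6-bromo-3-hydroxy-3,4-dihydro-2H-chromen-8-yl]-2-[4-(benzyloxy)phenyl]-6-bromo-3,4-dihydro-2H-chromen-3-ol | C(c1ccccc1)Oc1ccc([C@H]2Oc3cc(OCc4ccccc4)c(Br)cc3[C@@H](c3c(OCc4ccccc4)c(Br)cc4c3O[C@H](c3cc(OCc5ccccc5)c(OCc5ccccc5)cc3Br)[C@@H](O)C4)[C@@H]2O)cc1 | intermediate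
15 | (2R,3S,4S)-4-[(2R,3S)-2-(3,4-dihydroxyphenyl)-3,7-dihydroxy-3,4-dihydro-2H-chromen-8-yl]-2-(4-hydroxyphenyl)-3,4-dihydro-2H-chromene-3,7-diol | Oc1ccc([C@H]2Oc3cc(O)ccc3[C@@H](c3c(O)ccc4c3O[C@H](c3ccc(O)c(O)c3)[C@@H](O)C4)[C@@H]2O)cc1 | target

**Totals**

Total step count: 8. Longest linear sequence: 5 steps (steps 4, 5, 6, 7, 8; the lines 1, 2, 3, 7, 8 and 1, 5, 6, 7, 8 are equally long).

**Three steps most likely to fail, with fallbacks**

Step 2 (the same operation is used in step 5). The cold alkaline peroxide stage may run on to the flavonol or divert to an aurone. The fallback separates ring closure from hydroxylation. It sets out from chalcone 4, now isolated after the aldol stage. NaOAc in refluxing EtOH closes it by plain oxa-Michael addition to the racemic flavanone 7-(benzyloxy)-2-[4-(benzyloxy)phenyl]-6-bromo-2,3-dihydro-4H-chromen-4-one F1. TMSOTf/Et3N in CH2Cl2 at 0 °C gives the silyl enol ether {7-(benzyloxy)-2-[4-(benzyloxy)phenyl]-6-bromo-2H-chromen-4-yl}oxy(trimethyl)silane F2. Rubottom oxidation with dimethyldioxirane in acetone at −40 °C (attack anti to the 2-aryl group), then mild acidic work-up, brings the route back to 5.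

Step 6 (the same resolution is used in step 3). The resolution may be too unselective, or the ionic hydrogenation may also touch the left-over ketone. The fallback sets the configuration by catalytic asymmetric epoxidation instead. It sets out from 2. MOMCl/iPr2NEt in CH2Cl2 gives 1-[4-(benzyloxy)-5-bromo-2-(methoxymethoxy)phenyl]ethanone F3. Claisen–Schmidt condensation with 8 gives (E)-1-[4-(benzyloxy)-5-bromo-2-(methoxymethoxy)phenyl]-3-[4,5-bis(benzyloxy)-2-bromophenyl]prop-2-en-1-one F4. Juliá–Colonna epoxidation (poly-L-leucine, urea–hydrogen peroxide, DBU, THF) gives [(2R,3S)-3-[4,5-bis(benzyloxy)-2-bromophenyl]oxiran-2-yl][4-(benzyloxy)-5-bromo-2-(methoxymethoxy)phenyl]methanone F5. HCl/MeOH removes the MOM group and the freed phenol opens the epoxide at the benzylic carbon (C3 keeps the epoxide configuration, and the trans ring closes), giving 10 as the (2R,3R)-enantiomer only. Complete reduction with the same Ru catalyst and then Et3SiH/TFA needs neither a resolution nor chemoselectivity, and the route is rejoined at 12. The same sequence with aldehyde 3 would replace the resolution in step 3.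

Step 7. The brominated benzo ring of 12 is only moderately nucleophilic, so self-alkylation of 6 at its own C8, oligomers and the 4β epimer may take over under Lewis acid. The fallback captures the cation as a storable thioether and releases it under neutral conditions. It sets out from 6. Phenylmethanethiol with catalytic BF3·OEt2 in CH2Cl2 at −20 °C gives (2R,3R,4R)-7-(benzyloxy)-4-(benzylsulfanyl)-2-[4-(benzyloxy)phenyl]-6-bromo-3,4-dihydro-2H-chromen-3-ol F6 (either C4 epimer serves). AgBF4 in THF at 0 °C with 12 (3 equiv) then activates the sulfur only, and the route is rejoined at 14.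

**Further compounds**

F1 | step 2 | rac-(2S)-7-(benzyloxy)-2-[4-(benzyloxy)phenyl]-6-bromo-2,3-dihydro-4H-chromen-4-one (racemate; 2S enantiomer drawn) | O=C1C[C@@H](c2ccc(OCc3ccccc3)cc2)Oc2cc(OCc3ccccc3)c(Br)cc21
F2 | step 2 | rac-(2S)-{7-(benzyloxy)-2-[4-(benzyloxy)phenyl]-6-bromo-2H-chromen-4-yl}oxy(trimethyl)silane (racemate; 2S enantiomer drawn) | C[Si](C)(C)OC1=C[C@@H](c2ccc(OCc3ccccc3)cc2)Oc2cc(OCc3ccccc3)c(Br)cc21
F3 | step 6 | 1-[4-(benzyloxy)-5-bromo-2-(methoxymethoxy)phenyl]ethanone | CC(=O)c1cc(Br)c(OCc2ccccc2)cc1OCOC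
F4 | step 6 | (E)-1-[4-(benzyloxy)-5-bromo-2-(methoxymethoxy)phenyl]-3-[4,5-bis(benzyloxy)-2-bromophenyl]prop-2-en-1-one | O=C(/C=C/c1cc(OCc2ccccc2)c(OCc2ccccc2)cc1Br)c1cc(Br)c(OCc2ccccc2)cc1OCOC
F5 | step 6 | [(2R,3S)-3-[4,5-bis(benzyloxy)-2-bromophenyl]oxiran-2-yl][4-(benzyloxy)-5-bromo-2-(methoxymethoxy)phenyl]methanone | O=C([C@@H]1O[C@H]1c1cc(OCc2ccccc2)c(OCc2ccccc2)cc1Br)c1cc(Br)c(OCc2ccccc2)cc1OCOC
F6 | step 7 | (2R,3R,4R)-7-(benzyloxy)-4-(benzylsulfanyl)-2-[4-(benzyloxy)phenyl]-6-bromo-3,4-dihydro-2H-chromen-3-ol | C(c1ccccc1)S[C@H]1[C@H](O)[C@@H](c2ccc(OCc3ccccc3)cc2)Oc2cc(OCc3ccccc3)c(Br)cc21
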